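The earlier runs and the new flask were generated by integration with constants of no real substance; noise was put on by code.

The slowness of target in the north-east flask, the very flask asked about, is what speaks of [substrate], which no column shows.

in all of them: substrate 20 mM

| run | remark | time |
|---|---|---|
| north-east | the very flask that is asked about, followed so far |  |
| flask |  | 1.0 h |

north-east run (percent of the substrate charged)

| time / min | target / % | side product A / % |
|---|---|---|
| 2.50 | 4 | 2 |
| 5.00 | 10 | 1 |
| 8.00 | 12 | 0 |
| 15.0 | 19 | 2 |
| 30.0 | 28 | 3 |

(each reading ± 1.5 percentage points)

1. target present at 1.0 h, in percent of the substrate charged
2. side product A present at 1.0 h, in percent of the substrate charged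
3. substrate present at 1.0 h, in percent of the substrate charged
4. homo dimer present at 1.0 h, in percent of the substrate charged

- in percentages every species weighs as the substrate in it: one homo dimer counts as two
- a reading or a percentage of target counts all its forms, free or not

Read down the target column. The first 8.00 min give 12%, and the 15.0 min from 15.0 min to 30.0 min give 9 percentage points. Per minute, the later window runs at 0.400 of the earlier one. The last row holds target and side product A at 31.0% together, so with these as the sole sinks, [substrate] would stand at 69.0% of its charge. The slope, as read, has fallen further than that, so my reckoning supposes a loss unseen in the columns that takes substrate.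

My own reckoning takes the slope of target as proportional to [substrate] and lets the reciprocal of [substrate] grow evenly with time. [Substrate] is then the charge divided by one plus time over a single constant. The mid-times of the two windows give 8.33 min for the time in which [substrate] falls to half its charge, in this reckoning a second-order half-life, here called the dimer time. It is a reading, loose by the 1.5 points on each reading of target. At 1.0 h it gives substrate 12.2%, and the summed slope gives target 38.9%. With side product A taken at 3% from the last row, and with this reckoning supposing no further species that holds substrate, the remainder is homo dimer, 45.9%.

The forecast is 40% target, 3% side product A, 32% substrate and 25% homo dimer: “I can't distinguish these, so I take a middle value with wide ranges”. It stands near my reckoning on target but differs on the split, with more substrate and less homo dimer.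

The flask gives 35.6% target, 3.34% side product A, 8.22% substrate and 42.9% homo dimer.

    intermediate A → side product A (k = 0.00920 s⁻¹)
    substrate + target ⇌ idle adduct, settled at all times (K = 230 M⁻¹)
    intermediate A → intermediate B (k = 5.00 × 10⁻⁴ s⁻¹)
    intermediate B ⇌ intermediate C (K = 0.270, k = 2.40 × 10⁻⁴ s⁻¹)
    substrate → intermediate A (k = 3.80 × 10⁻⁵ s⁻¹)
    intermediate B → side product B (k = 9.40 × 10⁻⁴ s⁻¹)
    2 substrate → homo dimer (k = 0.0270 M⁻¹ s⁻¹)
    intermediate C → decomposed reagent (k = 4.40 × 10⁻⁴ s⁻¹)
    substrate → target (k = 3.80 × 10⁻⁴ s⁻¹)

Part of the shortfall in target goes with the loss of 2 substrate to homo dimer and part with the time allowed. Target stands at 35.6% in this flask, at 55.2% in the same run without that loss, and at 50.4% in the run left ten times as long. The dimer time of 8.33 min put this flask at 12.2% substrate and 45.9% homo dimer, where it holds 8.22% and 42.9%. For the same flask read at 15 min, the dimer time gives 35.7% substrate, and that flask holds 32.8%.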